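## Analysis of the target

Target 24 is the 4-methoxybenzoate of a trans-fused bicyclo[5.3.0]decane (hydroazulene) with a quaternary methyl at the ring fusion, a tertiary isopropyl carbinol, a secondary ester and a trisubstituted epoxide. Atoms are numbered C1 (methyl-bearing fusion carbon), C2 and C3 (CH2), C4 (isopropyl carbinol), C5 (fusion CH), C6 (ester-bearing CH), C7 (CH2), C8 and C9 (epoxide carbons, methyl on C8) and C10 (CH2); in this numbering 24 is 1R,4R,5S,6S,8R,9S. If the face of the C1 methyl is called α, the C4 hydroxyl is also α, while H5, the isopropyl group, the C6 oxygen and the epoxide oxygen are β. The fusion is therefore trans, H5 and the C6 oxygen are syn, and all five other stereocentres lie within three bonds of C1. Sensitive groups are the epoxide (acid), the ester (base, organometallics) and the tertiary alcohol; the intermediates add a skipped 1,4-diene whose doubly activated CH2 groups can be drawn into conjugation by base, and a β-hydroxy ketone that can eliminate. The hard parts are the quaternary C1 in a five–seven system, the trans fusion next to it, and an absolute configuration that must be created catalytically. The strategy rests on the five-membered ring C1–C5: a cyclopentane with oxygen on C4, fused through the quaternary C1, is the retron of a Nazarov cyclisation, with C4 as the dienone carbonyl, C1 as the substituted terminus and C2 as an unsubstituted CH2 terminus. Once C1 is set as the only stereocentre, its pseudo-axial methyl is the control element for C5, C6, C4 and the epoxide.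

## Retrosynthetic reasoning

24 ⇒ 23. The two C–O bonds of the epoxide at C8 and C9 are cut first. The epoxide tolerates Lewis acids, single-electron reductants and organometallics least, and in 23 the C8=C9 alkene is the only nucleophilic alkene left. The forward step must deliver oxygen to the β face; the axial C1 methyl, 1,3 to C9, shields the α face.

23 ⇒ 21 + 22. The ester C–O bond at C6 is cut. Late acylation keeps the ester away from the organometallic step, and 21 offers one secondary and one tertiary hydroxyl, so no protecting group is needed.

21 ⇒ 20. The C4–isopropyl bond is cut, which returns the ketone that the key step leaves at C4. The addition must come from the β face and outrun enolisation; in trans-fused 20 the α face of C4 is closed by the C1 methyl.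

20 ⇒ 19 ⇒ 18. The C6–O and C5–H bonds are traced back to the C5=C6 enone 18 through epoxy ketone 19. C6 cannot be oxygenated in a saturated ring, but it is the β-carbon of the enone that the key step delivers. Nucleophilic epoxidation, then reductive cleavage of the C5–O bond, keeps the C6–O bond and lets C5 be protonated. Both events at C5 must occur anti to the C1 methyl; this gives the syn relation of H5 and the C6 oxygen and the trans fusion.

18 ⇒ 17. A methoxycarbonyl group is added at C3. It has no counterpart in the target; it polarises the dienone and gives the Lewis acid a second binding site, and it is removed by dealkoxycarbonylation.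

17 ⇒ 16. The C1–C2 bond is cut, opening the five-membered ring to the cross-conjugated divinyl ketone 16. Cutting here, and not at C4–C5 or C3–C4, creates the quaternary carbon in the ring-forming step from a tetrasubstituted ring alkene and an unhindered CH2 terminus, and leaves a precursor with no stereocentre. The forward reaction, a conrotatory 4π electrocyclisation on a chiral Lewis acid, has to control only the sense of rotation.

16 ⇒ 13 ⇒ 10 + 11. The exocyclic methylene (C2) is removed as a Mannich one-carbon unit, and the C3–C4 bond is cut between ring acid 10 and malonate half-ester salt 11. The reactive 2-methylene β-keto ester thus appears only at the end of the sequence.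

10 ⇒ 9 ⇒ 8 ⇒ 7. The ring methyl that becomes the C1 methyl is disconnected at its C–CH3 bond. A tetrasubstituted enoate of fixed geometry follows from enol triflate 8 of cyclic β-keto ester 7.

7 ⇒ 6. The ring alkene that becomes C8=C9 is cut by a ring-closing metathesis transform. A one-carbon ring expansion of a six-membered β,γ-unsaturated ketone with a diazoacetate ester would use cheaper materials, but it leaves open which of two similar α-CH2 groups migrates. Metathesis fixes the alkene position relative to the β-keto ester by construction.

6 ⇒ 4 + 5 and 4 ⇒ 1 + 2. The bond between the β-keto ester α-carbon and the homoallyl chain is cut (enolate alkylation with 5). Compound 4 comes from acid 1 and 2 by C-acylation and alcoholysis.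

## Alternatives that were turned down

Alternative 1: The five-membered ring is not closed in the key step; C1–C2 and C4–C5 are disconnected together. Forward, a chiral copper–carbene catalyst (from Cu(OTf)2 and an imidazolinium salt) would add a vinylaluminium reagent to one of the two homotopic β-carbons of the achiral dienone 3,6-dimethylcyclohepta-2,6-dien-1-one A2. The aluminium enolate would be intercepted by an isopropyl-bearing aldehyde to give the trans aldol 2-(1-hydroxy-2-methylpropyl)-3,6-dimethyl-3-vinylcyclohept-6-en-1-one A1.
- For it: enantioselective copper-catalysed conjugate additions that create quaternary carbons on cyclic enones are established, which the asymmetric Nazarov closure onto a fully substituted terminus is not. The anti relation of the vinyl group and the aldol side chain fixes the trans C1/C5 relation by a well-understood enolate trapping, whereas the chosen route relies on a late protonation at C5. On both points this alternative is stronger.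
- Against it: no ring is formed. The vinyl terminus (C3) must still be joined to C4 while the tertiary carbinol is built. The ketone of A1 sits on C6 and its enone alkene on C7=C8, so a deconjugation to C8=C9 and a stereoselective C6 reduction follow. The hindered aluminium enolate next to a new quaternary carbon must add to a branched aldehyde without retro-aldol.
- Comparison: the chosen strategy gives the bicyclic skeleton, the quaternary carbon and correctly placed handles at C4, C5/C6 and C8/C9 in one catalytic step, with a shorter path after it.

Alternative 2: The seven-membered ring is closed last. An intramolecular [2+2] photocycloaddition of an enone forms C1–C10 and C5–C9, and retro-aldol cleavage of C5–C9 after removal of an acetate opens the cyclobutane to the C6-silyloxy bicyclo[5.3.0]decane-4,9-dione A3.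
- For it: photocycloaddition is one of the best ways to bond to a hindered quaternary carbon, and the sequence amounts to a Michael closure that would fail thermally. A3 already carries the C6 oxygen with C5 and C6 arranged. That is stronger than the chosen route on the two centres that there depend on facial selectivity in an epoxidation and a protonation.
- Against it: the absolute configuration must come from an enantiopure C6 silyloxy precursor made separately. A3 has ketones at C4 and C9 that must be told apart before the isopropyl addition. The C9 ketone with its C8 methyl stereocentre must be turned regioselectively into the C8=C9 alkene (enolisation towards C8, not C10). The straight versus crossed mode of cycloaddition depends on the tether, and irradiation limits scale.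
- Comparison: the chosen strategy is catalytic in chirality and has the C8=C9 alkene in place from the first ring-forming step.

Alternative 3: This plan starts from the chiral pool and disconnects the seven-membered ring entirely. Ozonolysis of the ring alkene of the triethylsilyl ether of (S)-terpinen-4-ol A5, then aldol condensation of the keto aldehyde (C1–C5 bond), gives 5-isopropyl-2-methyl-5-(triethylsilyloxy)cyclopent-1-ene-1-carbaldehyde A4, which holds C1 to C6.
- For it: its key step is the most reliable of the four. The tertiary isopropyl carbinol at C4 is present from the start with defined configuration, so the organocerium addition to a hindered enolisable ketone, a real weakness of the chosen route, is avoided.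
- Against it: A4 postpones every hard problem. The quaternary C1 would have to be made by conjugate addition to the fully substituted β-carbon of an enal under control of the remote C4 centre. Four more carbons and the seven-membered ring must be annulated, C5 and C6 remain unset, and the enantiomeric purity of the terpene limits that of the product. It is the longest plan after its key step.
- Comparison: the chosen strategy puts the quaternary centre and both rings into one step and pays with a later, sterically controlled installation of C4.

Key step: step 9

Assumption: the sense of induction of the copper–bis(oxazoline) catalyst cannot be predicted with confidence; the ligand enantiomer that leads to 17 is found by a test reaction.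

## Route

Step 1
Reactants: 1 but-3-enoic acid; 2 Meldrum's acid (2,2-dimethyl-1,3-dioxane-4,6-dione)
Product: 4 methyl 3-oxohex-5-enoate, via acyl Meldrum's acid 3 (not isolated)
Conditions: DCC, DMAP (cat.), CH2Cl2, 0 °C to rt; filter; then MeOH, reflux
Reagents that add atoms: methanol, CO
Why: Carbodiimide-mediated C-acylation of Meldrum's acid, then thermal acylketene formation and methanolysis, is a standard β-keto ester synthesis; low temperature and catalytic DMAP should keep the β,γ-alkene out of conjugation.

Step 2
Reactants: 4 methyl 3-oxohex-5-enoate; 5 4-bromo-2-methylbut-1-ene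
Product: 6 methyl 2-(3-methylbut-3-en-1-yl)-3-oxohex-5-enoate (racemic)
Conditions: NaH (1.0 equiv), THF/DMF, 0 °C; then 5, NaI (cat.), 50 °C
Reagents that add atoms: none
Why: Acetoacetic ester alkylation of the sodium enolate with a primary bromide under iodide catalysis; one equivalent of base should leave the γ-CH2 of the allyl ketone untouched.

Step 3
Reactants: 6 methyl 2-(3-methylbut-3-en-1-yl)-3-oxohex-5-enoate
Product: 7 methyl 5-methyl-2-oxocyclohept-4-ene-1-carboxylate (racemic)
Conditions: second-generation Grubbs catalyst RuCl2(=CHPh)(H2IMes)(PCy3) (5 mol%), 1,4-benzoquinone (10 mol%), CH2Cl2 (5 mM), 40 °C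
Reagents that add atoms: none
Why: Ring-closing metathesis of the monosubstituted with the 1,1-disubstituted alkene closes the seven-membered ring and places the trisubstituted alkene (later C8=C9) without regiochemical ambiguity; benzoquinone suppresses ruthenium hydride isomerisation of the allyl ketone.

Step 4
Reactants: 7 methyl 5-methyl-2-oxocyclohept-4-ene-1-carboxylate
Product: 8 methyl 5-methyl-2-(trifluoromethylsulfonyloxy)cyclohepta-1,4-diene-1-carboxylate
Conditions: i-Pr2NEt, Tf2O, CH2Cl2, −78 °C to 0 °C
Reagents that add atoms: trifluoromethanesulfonic anhydride, O=S(=O)(OS(=O)(=O)C(F)(F)F)C(F)(F)F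
Why: O-Sulfonylation of the β-keto ester enolate, the most acidic site, gives the enol triflate with the double bond between the ring carbons that become C5 and C1.

Step 5
Reactants: 8 methyl 5-methyl-2-(trifluoromethylsulfonyloxy)cyclohepta-1,4-diene-1-carboxylate
Product: 9 methyl 2,5-dimethylcyclohepta-1,4-diene-1-carboxylate
Conditions: Me2CuLi (from CuI and MeLi), Et2O, −78 °C to −30 °C
Reagents that add atoms: lithium dimethylcuprate, [Li+].C[Cu-]C
Why: Addition–elimination of the Gilman cuprate on the β-triflyloxy enoate installs the methyl that becomes the C1 methyl; ester and skipped diene should survive at low temperature.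

Step 6
Reactants: 9 methyl 2,5-dimethylcyclohepta-1,4-diene-1-carboxylate
Product: 10 2,5-dimethylcyclohepta-1,4-diene-1-carboxylic acid
Conditions: KOSiMe3, THF, rt to 40 °C; then aq. HCl (pH 3)
Reagents that add atoms: none
Why: Nucleophilic cleavage of the methyl ester by silanolate under anhydrous, weakly basic conditions, chosen over hot aqueous hydroxide to avoid conjugation of the skipped diene.

Step 7
Reactants: 10 2,5-dimethylcyclohepta-1,4-diene-1-carboxylic acid; 11 potassium methyl malonate
Product: 13 methyl 3-(2,5-dimethylcyclohepta-1,4-dien-1-yl)-3-oxopropanoate, via acyl imidazolide 12 (not isolated)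
Conditions: CDI, THF, rt; then 11, MgCl2, Et3N, MeCN, rt to 40 °C; aq. HCl work-up
Reagents that add atoms: 1,1'-carbonyldiimidazole, O=C(n1ccnc1)n1ccnc1 (its imidazolyl group is kept only in 12)
Why: Claisen-type C-acylation of the magnesium enolate of the malonate half-ester by the acyl imidazolide, with decarboxylation, gives the β-keto ester under nearly neutral conditions; a crossed Claisen condensation of hindered ester 9 with an acetate enolate would be sluggish and strongly basic.

Step 8
Reactants: 13 methyl 3-(2,5-dimethylcyclohepta-1,4-dien-1-yl)-3-oxopropanoate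
Product: 16 methyl 2-[(2,5-dimethylcyclohepta-1,4-dien-1-yl)carbonyl]prop-2-enoate, via Mannich base 14 (not isolated), via ammonium iodide 15 (not isolated)
Conditions: Me2N=CH2+ I−, i-Pr2NEt (1 equiv), CH2Cl2, rt; MeI, rt; then sat. aq. NaHCO3, 0 °C; dried solution used at once
Reagents that add atoms: dimethylmethyleneiminium iodide, C[N+](C)=C.[I-]; iodomethane, CI (its methyl group is kept only in 15)
Why: Mannich reaction with the preformed iminium salt, N-methylation and E1cB loss of trimethylamine unmask the 2-methylene β-keto ester only after all of 13 is consumed, which avoids Michael addition of 13 to 16.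

Step 9
Reactants: 16 methyl 2-[(2,5-dimethylcyclohepta-1,4-dien-1-yl)carbonyl]prop-2-enoate
Product: 17 methyl (1S)-4-hydroxy-1,8-dimethylbicyclo[5.3.0]deca-3,5,8-triene-3-carboxylate (target numbering; enol form of the β-keto ester)
Conditions: Cu(OTf)2 (10 mol%), t-Bu-box (11 mol%, the enantiomer that delivers the (1S) product), 4 Å MS, CH2Cl2, 0 °C to rt
Reagents that add atoms: none
Why: Proposed new method: two-point binding of the β-keto ester unit of 16 to the chiral divalent-copper Lewis acid gives a 3-oxidopentadienyl cation that closes by thermally allowed conrotatory 4π electrocyclisation, forming C1–C2 and the five-membered ring by union of the two dienone termini. The oxyallyl cation is held as the copper-bound β-keto ester enolate with the positive charge on C5; it loses a C6 proton to give the C5=C6 enone 17 and free the catalyst. The closest known reaction type is the copper–bis(oxazoline)- and copper–pybox-promoted asymmetric Nazarov cyclisation of 2-alkoxycarbonyl divinyl ketones, together with the racemic Cu(OTf)2-catalysed polarised variant; new here is that the electron-rich terminus is fully substituted, so torquoselectivity alone creates a quaternary stereocentre. C1 is the only stereocentre formed, and its configuration follows from the clockwise or counter-clockwise sense of conrotation, which the C2-symmetric ligand imposes by blocking one face of the chelated dienone as the methyl-bearing terminus turns towards the CH2 terminus. The step needs regioselective termination, and the polarisation of the substrate secures it: the enolate half stays on the ester-bearing C3 and the cation on C5, whose only β-hydrogens are on C6 because C1 is quaternary. The unsubstituted CH2 terminus keeps steric strain low while a bond is formed to a tetrasubstituted alkene carbon, and the isolated C8=C9 alkene is not conjugated with the cation and should stay in place. The C1 descriptor is S in 17 and R from 18 onwards only because the CIP priorities change.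

Step 10
Reactants: 17 methyl (1S)-4-hydroxy-1,8-dimethylbicyclo[5.3.0]deca-3,5,8-triene-3-carboxylate
Product: 18 (1R)-1,8-dimethylbicyclo[5.3.0]deca-5,8-dien-4-one (target numbering)
Conditions: LiCl, H2O (2 equiv), DMSO, 120 °C
Reagents that add atoms: none
Why: Krapcho dealkoxycarbonylation: chloride dealkylates the methyl ester and the β-keto carboxylate loses CO2; the quaternary C1 is not affected.

Step 11
Reactants: 18 (1R)-1,8-dimethylbicyclo[5.3.0]deca-5,8-dien-4-one
Product: 19 (1R,5R,6S)-5,6-epoxy-1,8-dimethylbicyclo[5.3.0]dec-8-en-4-one (epoxide oxygen β)
Conditions: 30% aq. H2O2, NaOH (0.3 equiv), MeOH, 0 °C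
Reagents that add atoms: hydrogen peroxide, OO
Why: Weitz–Scheffer epoxidation: hydroperoxide adds to C6 of the s-cis enone and the enolate closes onto oxygen at C5 anti to the vicinal, pseudo-axial C1 methyl, the control seen in alkaline peroxide epoxidation of steroidal 16-en-20-ones; this should give the 5β,6β-epoxide and set C6. The electron-rich C8=C9 alkene does not react with a nucleophilic oxidant.

Step 12
Reactants: 19 (1R,5R,6S)-5,6-epoxy-1,8-dimethylbicyclo[5.3.0]dec-8-en-4-one
Product: 20 (1R,5S,6S)-6-hydroxy-1,8-dimethylbicyclo[5.3.0]dec-8-en-4-one (trans-fused; H5 and 6-OH both β)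
Conditions: SmI2 (2.5 equiv), THF/MeOH, −90 °C; pH 7 buffer
Reagents that add atoms: none
Why: Two single-electron transfers from SmI2 cleave the C5–O bond α to the ketone and leave the C6–O bond, so C6 keeps its configuration. Methanol should protonate the samarium enolate at C5 from the β face, anti to the C1 methyl on the neighbouring carbon (axial protonation), which sets the trans fusion with H5 syn to the C6 hydroxyl.

Step 13
Reactants: 20 (1R,5S,6S)-6-hydroxy-1,8-dimethylbicyclo[5.3.0]dec-8-en-4-one
Product: 21 (1R,4R,5S,6S)-4-isopropyl-1,8-dimethylbicyclo[5.3.0]dec-8-ene-4,6-diol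
Conditions: i-PrMgCl, CeCl3 (4 equiv each; i-PrCeCl2 preformed at −78 °C), THF, −78 °C to −20 °C; aq. NH4Cl
Reagents that add atoms: isopropylmagnesium chloride, CC(C)[Mg]Cl
Why: Organocerium 1,2-addition suits an enolisable, hindered ketone; the first equivalent deprotonates the C6 hydroxyl. Attack on C4 should come from the β face, because the axial C1 methyl blocks the α face in a 1,3 relation; this gives the α hydroxyl and the β isopropyl group.

Step 14
Reactants: 21 (1R,4R,5S,6S)-4-isopropyl-1,8-dimethylbicyclo[5.3.0]dec-8-ene-4,6-diol; 22 4-methoxybenzoyl chloride
Product: 23 (1R,4R,5S,6S)-4-hydroxy-4-isopropyl-1,8-dimethylbicyclo[5.3.0]dec-8-en-6-yl 4-methoxybenzoate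
Conditions: pyridine, DMAP (cat.), CH2Cl2, 0 °C to rt
Reagents that add atoms: none
Why: Nucleophile-catalysed acylation takes the secondary, equatorial C6 hydroxyl; the tertiary C4 hydroxyl is too hindered to react.

Step 15
Reactants: 23 (1R,4R,5S,6S)-4-hydroxy-4-isopropyl-1,8-dimethylbicyclo[5.3.0]dec-8-en-6-yl 4-methoxybenzoate
Product: 24 (1R,4R,5S,6S,8R,9S)-8,9-epoxy-4-hydroxy-4-isopropyl-1,8-dimethylbicyclo[5.3.0]decan-6-yl 4-methoxybenzoate (target, CNP0235939.1)
Conditions: mCPBA, NaHCO3, CH2Cl2, 0 °C
Reagents that add atoms: 3-chloroperbenzoic acid, O=C(OO)c1cccc(Cl)c1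
Why: Prilezhaev epoxidation of the only remaining electron-rich alkene; the peracid should approach C8=C9 from the β face, anti to the axial C1 methyl (1,3 to C9), while the equatorial C6 ester leaves that face open. The buffer protects the acid-sensitive epoxide.

## Compound list

1 | but-3-enoic acid | C=CCC(=O)O | starting material
2 | Meldrum's acid (2,2-dimethyl-1,3-dioxane-4,6-dione) | CC1(C)OC(=O)CC(=O)O1 | starting material
3 | 5-(1-hydroxybut-3-en-1-ylidene)-2,2-dimethyl-1,3-dioxane-4,6-dione (acyl Meldrum's acid, not isolated) | C=CCC(O)=C1C(=O)OC(C)(C)OC1=O | intermediate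
4 | methyl 3-oxohex-5-enoate | C=CCC(=O)CC(=O)OC | intermediate
5 | 4-bromo-2-methylbut-1-ene | CC(=C)CCBr | starting material
6 | methyl 2-(3-methylbut-3-en-1-yl)-3-oxohex-5-enoate (racemic) | C=CCC(=O)C(CCC(C)=C)C(=O)OC | intermediate
7 | methyl 5-methyl-2-oxocyclohept-4-ene-1-carboxylate (racemic) | COC(=O)C1CCC(C)=CCC1=O | intermediate
8 | methyl 5-methyl-2-(trifluoromethylsulfonyloxy)cyclohepta-1,4-diene-1-carboxylate | COC(=O)C1=C(OS(=O)(=O)C(F)(F)F)CC=C(C)CC1 | intermediate
9 | methyl 2,5-dimethylcyclohepta-1,4-diene-1-carboxylate | COC(=O)C1=C(C)CC=C(C)CC1 | intermediate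
10 | 2,5-dimethylcyclohepta-1,4-diene-1-carboxylic acid | OC(=O)C1=C(C)CC=C(C)CC1 | intermediate
11 | potassium methyl malonate (potassium 3-methoxy-3-oxopropanoate) | COC(=O)CC(=O)[O-].[K+] | starting material
12 | (2,5-dimethylcyclohepta-1,4-dien-1-yl)(imidazol-1-yl)methanone (acyl imidazolide, not isolated) | O=C(C1=C(C)CC=C(C)CC1)n1ccnc1 | intermediate
13 | methyl 3-(2,5-dimethylcyclohepta-1,4-dien-1-yl)-3-oxopropanoate | COC(=O)CC(=O)C1=C(C)CC=C(C)CC1 | intermediate
14 | methyl 2-[(dimethylamino)methyl]-3-(2,5-dimethylcyclohepta-1,4-dien-1-yl)-3-oxopropanoate (Mannich base, racemic, not isolated) | COC(=O)C(CN(C)C)C(=O)C1=C(C)CC=C(C)CC1 | intermediate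
15 | [3-(2,5-dimethylcyclohepta-1,4-dien-1-yl)-2-(methoxycarbonyl)-3-oxopropyl]trimethylammonium iodide (racemic, not isolated) | COC(=O)C(C[N+](C)(C)C)C(=O)C1=C(C)CC=C(C)CC1.[I-] | intermediate
16 | methyl 2-[(2,5-dimethylcyclohepta-1,4-dien-1-yl)carbonyl]prop-2-enoate | C=C(C(=O)OC)C(=O)C1=C(C)CC=C(C)CC1 | intermediate
17 | methyl (1S)-4-hydroxy-1,8-dimethylbicyclo[5.3.0]deca-3,5,8-triene-3-carboxylate (target numbering; enol form) | COC(=O)C1=C(O)C2=CCC(C)=CC[C@@]2(C)C1 | intermediate
18 | (1R)-1,8-dimethylbicyclo[5.3.0]deca-5,8-dien-4-one | O=C1CC[C@]2(C)CC=C(C)CC=C12 | intermediate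
19 | (1R,5R,6S)-5,6-epoxy-1,8-dimethylbicyclo[5.3.0]dec-8-en-4-one (epoxide β, anti to the C1 methyl) | O1[C@H]2CC(C)=CC[C@@]3(C)CCC(=O)[C@]123 | intermediate
20 | (1R,5S,6S)-6-hydroxy-1,8-dimethylbicyclo[5.3.0]dec-8-en-4-one (trans-fused) | O[C@H]1CC(C)=CC[C@@]2(C)CCC(=O)[C@H]12 | intermediate
21 | (1R,4R,5S,6S)-4-isopropyl-1,8-dimethylbicyclo[5.3.0]dec-8-ene-4,6-diol | O[C@H]1CC(C)=CC[C@@]2(C)CC[C@@](O)(C(C)C)[C@H]12 | intermediate
22 | 4-methoxybenzoyl chloride | COc1ccc(cc1)C(Cl)=O | starting material
23 | (1R,4R,5S,6S)-4-hydroxy-4-isopropyl-1,8-dimethylbicyclo[5.3.0]dec-8-en-6-yl 4-methoxybenzoate | COc1ccc(C(=O)O[C@H]2CC(C)=CC[C@@]3(C)CC[C@@](O)(C(C)C)[C@H]23)cc1 | intermediate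
24 | (1R,4R,5S,6S,8R,9S)-8,9-epoxy-4-hydroxy-4-isopropyl-1,8-dimethylbicyclo[5.3.0]decan-6-yl 4-methoxybenzoate | COc1ccc(C(=O)O[C@H]2C[C@@]3(C)O[C@H]3C[C@@]3(C)CC[C@@](O)(C(C)C)[C@H]23)cc1 | target

## Step count and least certain steps

Total step count: 15. Longest linear sequence: 15 steps (1 to 24); compounds 2, 5, 11 and 22 enter as purchased building blocks.

Step 9 (key step, beyond precedent).
- What may go wrong: insufficient torquoselectivity, because the two groups that turn at the C1 terminus (methyl and the ring CH2 C10) are similar in size. Also slow turnover through binding of product 17 to copper, a Wagner–Meerwein methyl shift from C1 to the C5 cation in competition with loss of the C6 proton, and oligomerisation of 16.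
- Fallback with known chemistry, from 16 back to 18: cyclisation with Cu(OTf)2 alone, a Lewis-acid-catalysed polarised Nazarov cyclisation, gives the racemic β-keto ester methyl 4-hydroxy-1,8-dimethylbicyclo[5.3.0]deca-3,5,8-triene-3-carboxylate F1. Krapcho dealkoxycarbonylation as in step 10 gives the racemic dienone 1,8-dimethylbicyclo[5.3.0]deca-5,8-dien-4-one F2. Corey–Bakshi–Shibata reduction of F2 with (S)-Me-CBS and catecholborane (toluene, −78 °C) should reduce both enantiomers under catalyst control to 4R alcohols. The racemate thus becomes two diastereomers: the (1R,4R) allylic alcohol 1,8-dimethylbicyclo[5.3.0]deca-5,8-dien-4-ol F3 (hydroxyl trans to the C1 methyl) and its (1S,4R) diastereomer F4 (hydroxyl cis to the methyl). They are separated by chromatography, and F3 is oxidised with MnO2 (CH2Cl2, rt) to 18.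

Step 12.
- What may go wrong: protonation of the samarium enolate from the α face, which would give the cis-fused ketone, and β-elimination of the C6 oxygen on work-up, which would return 18.
- Fallback, from 18 back to 21, that sets C5 by a stereospecific 1,2-hydride shift instead of a protonation: Corey–Bakshi–Shibata reduction with (R)-Me-CBS and catecholborane gives the (1R,4S) allylic alcohol F5 (hydroxyl cis to the C1 methyl). VO(acac)2-catalysed epoxidation with tert-butyl hydroperoxide delivers oxygen to C5=C6 on the face of the hydroxyl and gives the 5α,6α-epoxy-4α-alcohol F6. BF3·OEt2 (CH2Cl2, −78 °C) opens the epoxide at the tertiary C5 while the C4 hydrogen, anti to the breaking C–O bond, migrates to C5 (semipinacol rearrangement); this gives the trans-fused 6α-hydroxy ketone F7, the C6 epimer of 20. i-PrMgCl/CeCl3 as in step 13 gives the 4α,6α-diol F8. Dess–Martin oxidation of the secondary alcohol gives the 4-hydroxy-6-ketone F9. Evans–Saksena reduction with Me4NBH(OAc)3 (MeCN/AcOH, −30 °C), in which the α-oriented C4 hydroxyl delivers hydride to the α face of the C6 carbonyl, gives 21.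

Step 11.
- What may go wrong: poor facial selectivity in the ring closure of the β-peroxy enolate, and hydroxide-induced conjugation of the skipped diene through deprotonation at C7.
- Fallback without base and with a directing group, from 18 back to 19: reduction with (S)-Me-CBS and catecholborane gives the (1R,4R) allylic alcohol F3, the compound already met in the fallback to step 9. VO(acac)2/tert-butyl hydroperoxide epoxidation syn to the β hydroxyl, which is also the face anti to the C1 methyl, gives the 5β,6β-epoxy-4β-alcohol F10. Dess–Martin oxidation gives 19.

Step 13.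
- What may go wrong: enolisation of 20 at C3 or C5, reduction of the ketone by β-hydride transfer from the isopropyl reagent, and retro-aldol opening of the cerium aldolate.
- Fallback, from 20 back to 21: addition of the smaller, non-reducing sp2 nucleophile isopropenylmagnesium bromide/CeCl3 (THF, −78 °C) gives the isopropenyl diol F11. Hydrogenation with RhCl(PPh3)3 (H2, benzene, rt), which saturates a 1,1-disubstituted alkene much faster than the trisubstituted ring alkene, gives 21.

Step 8.
- What may go wrong: loss of 16 before it reaches the catalyst, by Michael addition of amine or of unreacted 13 and by hetero-Diels–Alder dimerisation.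
- Fallback that forms 16 by a neutral oxidation as the last operation, from 9 back to 16: reduction with i-Bu2AlH (CH2Cl2, −78 °C) gives the allylic alcohol (2,5-dimethylcyclohepta-1,4-dien-1-yl)methanol F12. Oxidation with MnO2 gives 2,5-dimethylcyclohepta-1,4-diene-1-carbaldehyde F13. Addition of [α-(methoxycarbonyl)vinyl]diisobutylaluminium (from methyl propiolate, i-Bu2AlH and N-methylmorpholine N-oxide) gives the Morita–Baylis–Hillman-type alcohol methyl 2-[(2,5-dimethylcyclohepta-1,4-dien-1-yl)(hydroxy)methyl]prop-2-enoate F14. Dess–Martin oxidation gives 16.

## Further compounds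

F1 | step 9 | methyl 4-hydroxy-1,8-dimethylbicyclo[5.3.0]deca-3,5,8-triene-3-carboxylate (racemic) | COC(=O)C1=C(O)C2=CCC(C)=CCC2(C)C1
F2 | step 9 | 1,8-dimethylbicyclo[5.3.0]deca-5,8-dien-4-one (racemic) | O=C1CCC2(C)CC=C(C)CC=C12
F3 | step 9 | (1R,4R)-1,8-dimethylbicyclo[5.3.0]deca-5,8-dien-4-ol (hydroxyl trans to the C1 methyl) | O[C@@H]1CC[C@]2(C)CC=C(C)CC=C12
F4 | step 9 | (1S,4R)-1,8-dimethylbicyclo[5.3.0]deca-5,8-dien-4-ol (hydroxyl cis to the C1 methyl) | O[C@@H]1CC[C@@]2(C)CC=C(C)CC=C12
F5 | step 12 | (1R,4S)-1,8-dimethylbicyclo[5.3.0]deca-5,8-dien-4-ol (hydroxyl cis to the C1 methyl) | O[C@H]1CC[C@]2(C)CC=C(C)CC=C12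
F6 | step 12 | 5α,6α-epoxy-1,8-dimethylbicyclo[5.3.0]dec-8-en-4α-ol (C1 as in 18) | O1[C@@H]2CC(C)=CC[C@@]3(C)CC[C@H](O)[C@@]123
F7 | step 12 | trans-fused 6α-hydroxy-1,8-dimethylbicyclo[5.3.0]dec-8-en-4-one (C6 epimer of 20) | O[C@@H]1CC(C)=CC[C@@]2(C)CCC(=O)[C@H]12
F8 | step 12 | 4-isopropyl-1,8-dimethylbicyclo[5.3.0]dec-8-ene-4α,6α-diol (C6 epimer of 21) | O[C@@H]1CC(C)=CC[C@@]2(C)CC[C@@](O)(C(C)C)[C@H]12
F9 | step 12 | trans-fused 4α-hydroxy-4-isopropyl-1,8-dimethylbicyclo[5.3.0]dec-8-en-6-one | O=C1CC(C)=CC[C@@]2(C)CC[C@@](O)(C(C)C)[C@H]12
F10 | step 11 | 5β,6β-epoxy-1,8-dimethylbicyclo[5.3.0]dec-8-en-4β-ol (C1 as in 18) | O1[C@H]2CC(C)=CC[C@@]3(C)CC[C@@H](O)[C@]123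
F11 | step 13 | 1,8-dimethyl-4-(prop-1-en-2-yl)bicyclo[5.3.0]dec-8-ene-4,6-diol (configuration as in 21) | O[C@H]1CC(C)=CC[C@@]2(C)CC[C@@](O)(C(C)=C)[C@H]12
F12 | step 8 | (2,5-dimethylcyclohepta-1,4-dien-1-yl)methanol | OCC1=C(C)CC=C(C)CC1
F13 | step 8 | 2,5-dimethylcyclohepta-1,4-diene-1-carbaldehyde | O=CC1=C(C)CC=C(C)CC1
F14 | step 8 | methyl 2-[(2,5-dimethylcyclohepta-1,4-dien-1-yl)(hydroxy)methyl]prop-2-enoate (racemic) | C=C(C(=O)OC)C(O)C1=C(C)CC=C(C)CC1
A1 | alternative 1 | trans-2-(1-hydroxy-2-methylpropyl)-3,6-dimethyl-3-vinylcyclohept-6-en-1-one | C=C[C@]1(C)CCC(C)=CC(=O)[C@H]1[C@H](O)C(C)C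
A2 | alternative 1 | 3,6-dimethylcyclohepta-2,6-dien-1-one | CC1=CC(=O)C=C(C)CC1
A3 | alternative 2 | C6-silyloxy bicyclo[5.3.0]decane-4,9-dione (target numbering) | CC(C)(C)[Si](C)(C)O[C@H]1C[C@H](C)C(=O)C[C@@]2(C)CCC(=O)[C@H]12
A4 | alternative 3 | 5-isopropyl-2-methyl-5-(triethylsilyloxy)cyclopent-1-ene-1-carbaldehyde | CC1=C(C=O)[C@](O[Si](CC)(CC)CC)(C(C)C)CC1
A5 | alternative 3 | (S)-terpinen-4-ol | CC1=CC[C@](O)(C(C)C)CC1
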